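Locants: half N = rings A, C, B with O1, C2, C3, C4 (the 5,7,4'-trioxygenated flavanone). Half L = rings D, F, E with O1'', C2'', C3'', C4'' (the 7'',4'''-dioxygenated flavanone).
Cuts: 1) the five O-benzyl bonds. 2) C2–C3 of ring C, read as a radical conjugate addition, which places a CO2H on C2 and a double bond between C3 and C3''. 3) C3=C3'' (aldol and dehydration), giving a flavanone and an arylglyoxal. 4) C2''–ring E (conjugate addition to a chromone) and O1–C2 (phenol alkylation).
Forward order: ring F comes with the chromone and receives ring E. The open-chain half N (ring A ketone carrying O1–C2(ring B)–CO2R) is joined at C3=C3''. Ring C closes last.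
Enabling feature: C3 is alpha to C4=O and beta to C4''=O (the C4–C3–C3''–C4'' 1,4-diketone), so a C3=C3'' enedione accepts a radical at C3. C2 bears O1 and the p-oxygenated ring B, so its radical is stabilised, nucleophilic and available from an acid by loss of CO2.
Stereochemistry: C2'' comes from ligand-controlled palladium catalysis. C3 and C2 are relayed from C2'' in the ring closure (axial ring E shields one alkene face; trans half-chair). C3'' comes from thermodynamic protonation (trans).

Key step: step 12

Assumption: (R)-t-BuPyOx is taken to deliver ring E to the chromone face that gives 2''S, by analogy with the sense known for cyclic enones; if the sense is opposite, the antipodal ligand is used.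

Step 1
Reactants: 1 7-hydroxychromone
Product: 2 7-(benzyloxy)chromone
Conditions: BnBr, K2CO3, acetone, reflux
Reagents that add atoms: benzyl bromide, BrCc1ccccc1
Why: Williamson ether synthesis on the only OH group masks the ring D phenol until the last step.

Step 2
Reactants: 2 7-(benzyloxy)chromone; 3 4-(benzyloxy)phenylboronic acid
Product: 4 (2S)-7-(benzyloxy)-2-[4-(benzyloxy)phenyl]chroman-4-one
Conditions: Pd(OCOCF3)2 (5 mol%), (R)-t-BuPyOx (6 mol%), NH4PF6 (30 mol%), H2O (5 equiv), ClCH2CH2Cl, 60 °C
Reagents that add atoms: none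
Why: Palladium-catalysed asymmetric conjugate addition of an arylboronic acid to a chromone has close precedent for flavanones; the pyridine-oxazoline ligand decides the face of C2'' that receives ring E (2''S), and the near-neutral aqueous medium protonates the enolate without opening ring F.

Step 3
Reactants: 4 (2S)-7-(benzyloxy)-2-[4-(benzyloxy)phenyl]chroman-4-one
Product: 5 (2S)-7-(benzyloxy)-2-[4-(benzyloxy)phenyl]-4-(trimethylsilyloxy)-2H-chromene
Conditions: TMSOTf, Et3N, CH2Cl2, 0 °C; non-aqueous work-up, used crude
Reagents that add atoms: trimethylsilyl triflate, C[Si](C)(C)OS(=O)(=O)C(F)(F)F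
Why: Soft enolisation (silyl triflate plus amine) gives the silyl enol ether without a free metal enolate, so ring F should not open by E1cB loss of the O1'' aryloxide and C2'' is kept.

Step 4
Reactants: 6 4-(benzyloxy)phenylacetic acid
Product: 7 tert-butyl 4-(benzyloxy)phenylacetate
Conditions: Cl3CC(=NH)OtBu, CH2Cl2/cyclohexane, rt
Reagents that add atoms: tert-butyl 2,2,2-trichloroacetimidate, CC(C)(C)OC(=N)C(Cl)(Cl)Cl
Why: Alkylation of the carboxylic acid by the trichloroacetimidate installs an ester that can later be removed without base.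

Step 5
Reactants: 7 tert-butyl 4-(benzyloxy)phenylacetate
Product: 9 tert-butyl 2-bromo-2-[4-(benzyloxy)phenyl]acetate (racemic), via lithium enolate 8 (not isolated)
Conditions: LiN(SiMe3)2, THF, −78 °C; then NBS, −78 °C; NH4Cl quench
Reagents that add atoms: N-bromosuccinimide, O=C1CCC(=O)N1Br
Why: Electrophilic alpha-bromination of an ester enolate avoids radical bromination, which would attack the benzyl ether, and the new centre may be racemic because it is later erased as a planar radical.

Step 6
Reactants: 10 2,4,6-trihydroxyacetophenone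
Product: 11 2-hydroxy-4,6-bis(benzyloxy)acetophenone
Conditions: BnBr (2.1 equiv), K2CO3, DMF, rt
Reagents that add atoms: benzyl bromide, BrCc1ccccc1
Why: In this Williamson ether synthesis one ortho OH stays hydrogen-bonded to the acetyl group and is left free, so the para OH and one ortho OH are benzylated.

Step 7
Reactants: 11 2-hydroxy-4,6-bis(benzyloxy)acetophenone; 9 tert-butyl 2-bromo-2-[4-(benzyloxy)phenyl]acetate
Product: 12 tert-butyl 2-[2-acetyl-3,5-bis(benzyloxy)phenoxy]-2-[4-(benzyloxy)phenyl]acetate (racemic)
Conditions: K2CO3, DMF, rt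
Reagents that add atoms: none
Why: Williamson ether synthesis at a doubly activated (benzylic, alpha-ester) bromide forms O1–C2 and brings in C2, ring B and the carboxyl helper in one piece.

Step 8
Reactants: 12 tert-butyl 2-[2-acetyl-3,5-bis(benzyloxy)phenoxy]-2-[4-(benzyloxy)phenyl]acetate
Product: 13 arylglyoxal hydrate, tert-butyl 2-[3,5-bis(benzyloxy)-2-(2,2-dihydroxyacetyl)phenoxy]-2-[4-(benzyloxy)phenyl]acetate (racemic)
Conditions: SeO2, 1,4-dioxane/H2O, 90 °C
Reagents that add atoms: selenium dioxide, O=[Se]=O; water, O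
Why: Riley oxidation turns the acetyl CH3, the only readily enolised position, into the glyoxal, which is isolated as its stable hydrate.

Step 9
Reactants: 5 (2S)-7-(benzyloxy)-2-[4-(benzyloxy)phenyl]-4-(trimethylsilyloxy)-2H-chromene; 13 arylglyoxal hydrate
Product: 14 aldol, the (2''S,3''R)-trans flavanone 4 carrying at C3'' the group CH(OH)–C(=O)–Ar, where Ar is ring A of 13 (mixture of epimers at the carbinol carbon C3 and at C2)
Conditions: Yb(OTf)3 (10 mol%), THF/H2O (4:1), 0 °C to rt
Reagents that add atoms: none
Why: The lanthanide-triflate-catalysed Mukaiyama aldol addition in aqueous THF accepts glyoxal hydrates directly; C3'' should attack the aldehyde carbon anti to ring E, and the carbinol centre, formed as a mixture, is erased in step 10.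

Step 10
Reactants: 14 aldol
Product: 16 E-enedione tert-butyl ester (flavanone with a 3''-aroylmethylene group; both C2 epimers), via mesylate 15 (not isolated)
Conditions: MsCl, Et3N, CH2Cl2, −20 to 0 °C
Reagents that add atoms: none
Why: Mesylation and E1cB elimination (aldol dehydration) remove the C3'' proton and expel mesylate, a far better leaving group than the O1'' aryloxide, which should give the more stable E-alkene with the vinyl H beside C4''=O and the aroyl group beside C2''; C2'' keeps its spatial arrangement, and its descriptor becomes R only because C3'' now outranks ring E.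

Step 11
Reactants: 16 E-enedione tert-butyl ester
Product: 17 E-enedione acid (both C2 epimers)
Conditions: CF3CO2H/CH2Cl2 (1:4), 0 °C
Reagents that add atoms: none
Why: Acidolysis of the tert-butyl ester (E1 loss of isobutene) frees the acid without base, which could move the double bond into ring F.

Step 12
Reactants: 17 E-enedione acid
Product: 22 penta-O-benzyl biflavanone (2S,3R,2''S,3''R), via potassium carboxylate 18 (not isolated), via C2 benzylic radical 19 (not isolated), via C3'' keto radical 20 (not isolated), via potassium enolate 21 (not isolated)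
Conditions: Ir[dF(CF3)ppy]2(dtbbpy)PF6 (1 mol%), K2HPO4 (1 equiv), DMF (0.02 M, degassed), 450 nm LEDs, rt
Reagents that add atoms: none
Why: The photoexcited iridium complex oxidises carboxylate 18, CO2 is lost, and the nucleophilic radical 19 (stabilised by O1 and by the p-alkoxyphenyl ring B) adds to C3 of the C3=C3'' enedione to give the tertiary alpha-keto radical 20, which the reduced, divalent iridium complex turns into enolate 21, protonated by the KH2PO4 formed in the flask, so the cycle is redox-neutral. The closest known reaction type is the photoredox decarboxylative Giese (radical conjugate) addition of alpha-oxy and aryloxyacetic acids to enones, here run within one molecule. Ring C closes in the 6-exo-trig mode at the CH terminus C3, whereas the 7-endo alternative would have to attack the fully substituted C3''. C3 is controlled by C2'': allylic 1,3-strain with the aroyl group of the E-alkene holds ring E axial over one face of C3=C3'', so ring A and its tethered radical must approach from the other face, which gives 3R, and C2 is set in the same half-chair transition state with ring B pseudo-equatorial and anti to the bulky C3 substituent (2,3-trans, 2S); both C2 epimers of 17 converge on the same planar radical. C3'' is set last by protonation of 21, which is reversible in the phosphate medium and should settle on the diequatorial 2'',3''-trans arrangement (3''R). The step needs oxidation of the carboxylate alone (secured by the low oxidation potential of an alpha-aryloxy arylacetate relative to the aryl ethers), retention of the E geometry until the radical forms (favoured by low catalyst loading and by irradiation at 450 nm, where 17 should absorb little), and protonation of 21 faster than loss of the O1'' aryloxide (secured by the KH2PO4 present).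

Step 13
Reactants: 22 penta-O-benzyl biflavanone
Product: 23 target, (2S,3R,2''S,3''R)-3,3''-linked biflavanone
Conditions: H2 (1 atm), 10% Pd/C, THF/MeOH, rt
Reagents that add atoms: none
Why: Catalytic hydrogenolysis removes the five benzyl ethers under neutral conditions that neither enolise C3 or C3'' nor open rings C and F, so all four stereocentres persist.

Compound list
1 | 7-hydroxychromone | O=c1ccoc2cc(O)ccc12 | starting material
2 | 7-(benzyloxy)chromone | O=c1ccoc2cc(OCc3ccccc3)ccc12 | intermediate
3 | 4-(benzyloxy)phenylboronic acid | OB(O)c1ccc(OCc2ccccc2)cc1 | starting material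
4 | (2S)-7-(benzyloxy)-2-[4-(benzyloxy)phenyl]chroman-4-one | O=C1C[C@@H](c2ccc(OCc3ccccc3)cc2)Oc2cc(OCc3ccccc3)ccc12 | intermediate
5 | (2S)-7-(benzyloxy)-2-[4-(benzyloxy)phenyl]-4-(trimethylsilyloxy)-2H-chromene | C[Si](C)(C)OC1=C[C@@H](c2ccc(OCc3ccccc3)cc2)Oc2cc(OCc3ccccc3)ccc12 | intermediate
6 | 4-(benzyloxy)phenylacetic acid | OC(=O)Cc1ccc(OCc2ccccc2)cc1 | starting material
7 | tert-butyl 4-(benzyloxy)phenylacetate | CC(C)(C)OC(=O)Cc1ccc(OCc2ccccc2)cc1 | intermediate
8 | lithium enolate of 7 (not isolated) | [Li+].[O-]C(OC(C)(C)C)=Cc1ccc(OCc2ccccc2)cc1 | intermediate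
9 | tert-butyl 2-bromo-2-[4-(benzyloxy)phenyl]acetate (racemic) | CC(C)(C)OC(=O)C(Br)c1ccc(OCc2ccccc2)cc1 | intermediate
10 | 2,4,6-trihydroxyacetophenone | CC(=O)c1c(O)cc(O)cc1O | starting material
11 | 2-hydroxy-4,6-bis(benzyloxy)acetophenone | CC(=O)c1c(O)cc(OCc2ccccc2)cc1OCc1ccccc1 | intermediate
12 | tert-butyl 2-[2-acetyl-3,5-bis(benzyloxy)phenoxy]-2-[4-(benzyloxy)phenyl]acetate (racemic) | CC(=O)c1c(OCc2ccccc2)cc(OCc2ccccc2)cc1OC(C(=O)OC(C)(C)C)c1ccc(OCc2ccccc2)cc1 | intermediate
13 | arylglyoxal hydrate of 12 (racemic) | OC(O)C(=O)c1c(OCc2ccccc2)cc(OCc2ccccc2)cc1OC(C(=O)OC(C)(C)C)c1ccc(OCc2ccccc2)cc1 | intermediate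
14 | aldol (2''S,3''R; epimers at C3 and C2) | O=C1c2ccc(OCc3ccccc3)cc2O[C@H](c2ccc(OCc3ccccc3)cc2)[C@H]1C(O)C(=O)c1c(OCc2ccccc2)cc(OCc2ccccc2)cc1OC(C(=O)OC(C)(C)C)c1ccc(OCc2ccccc2)cc1 | intermediate
15 | mesylate of 14 (not isolated) | O=C1c2ccc(OCc3ccccc3)cc2O[C@H](c2ccc(OCc3ccccc3)cc2)[C@H]1C(OS(C)(=O)=O)C(=O)c1c(OCc2ccccc2)cc(OCc2ccccc2)cc1OC(C(=O)OC(C)(C)C)c1ccc(OCc2ccccc2)cc1 | intermediate
16 | E-enedione tert-butyl ester (C2'' spatially as in 4; epimers at C2) | O=C1c2ccc(OCc3ccccc3)cc2O[C@H](c2ccc(OCc3ccccc3)cc2)/C1=C\C(=O)c1c(OCc2ccccc2)cc(OCc2ccccc2)cc1OC(C(=O)OC(C)(C)C)c1ccc(OCc2ccccc2)cc1 | intermediate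
17 | E-enedione acid (epimers at C2) | O=C1c2ccc(OCc3ccccc3)cc2O[C@H](c2ccc(OCc3ccccc3)cc2)/C1=C\C(=O)c1c(OCc2ccccc2)cc(OCc2ccccc2)cc1OC(C(=O)O)c1ccc(OCc2ccccc2)cc1 | intermediate
18 | potassium carboxylate of 17 (not isolated) | [K+].O=C1c2ccc(OCc3ccccc3)cc2O[C@H](c2ccc(OCc3ccccc3)cc2)/C1=C\C(=O)c1c(OCc2ccccc2)cc(OCc2ccccc2)cc1OC(C(=O)[O-])c1ccc(OCc2ccccc2)cc1 | intermediate
19 | C2 benzylic alpha-aryloxy radical (not isolated) | O=C1c2ccc(OCc3ccccc3)cc2O[C@H](c2ccc(OCc3ccccc3)cc2)/C1=C\C(=O)c1c(OCc2ccccc2)cc(OCc2ccccc2)cc1O[CH]c1ccc(OCc2ccccc2)cc1 | intermediate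
20 | C3'' alpha-keto radical, ring C closed (not isolated) | O=C1c2ccc(OCc3ccccc3)cc2O[C@H](c2ccc(OCc3ccccc3)cc2)[C]1[C@H]1C(=O)c2c(OCc3ccccc3)cc(OCc3ccccc3)cc2O[C@@H]1c1ccc(OCc2ccccc2)cc1 | intermediate
21 | potassium C3''=C4'' enolate (not isolated) | [K+].[O-]C1=C([C@H]2C(=O)c3c(OCc4ccccc4)cc(OCc4ccccc4)cc3O[C@@H]2c2ccc(OCc3ccccc3)cc2)[C@@H](c2ccc(OCc3ccccc3)cc2)Oc2cc(OCc3ccccc3)ccc12 | intermediate
22 | penta-O-benzyl biflavanone (2S,3R,2''S,3''R) | O=C1c2ccc(OCc3ccccc3)cc2O[C@H](c2ccc(OCc3ccccc3)cc2)[C@H]1[C@H]1C(=O)c2c(OCc3ccccc3)cc(OCc3ccccc3)cc2O[C@@H]1c1ccc(OCc2ccccc2)cc1 | intermediate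
23 | target biflavanone (2S,3R,2''S,3''R) | O=C1c2ccc(O)cc2O[C@H](c2ccc(O)cc2)[C@H]1[C@H]1C(=O)c2c(O)cc(O)cc2O[C@@H]1c1ccc(O)cc1 | target

Total step count: 13.
Longest linear sequence: 9 (steps 4, 5, 7, 8, 9, 10, 11, 12, 13).

Steps most likely to fail

Step 12. The catalyst may sensitise E/Z isomerisation of the enedione before the radical forms, which would erode the facial control at C3 and, with it, the configuration at C2. The phosphate base may move the double bond into ring F, and the enolate may lose the O1'' aryloxide before it is protonated.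
The fallback builds ring C before the halves are joined. It sets out from 11, 3 and 4 and comes back at 22.
- Compound 11 is condensed with DMF dimethyl acetal to the enaminone F1, which is closed with HCl to 5,7-bis(benzyloxy)chromone F2.
- Addition of 3 under the conditions of step 2 gives (2S)-tri-O-benzylnaringenin F3.
- Compounds 4 and F3 are bound one after the other to iPr2Si(OTf)2 with Et3N, giving the mixed diisopropylsilyl bis-enol ether F4.
- Oxidation with (NH4)2Ce(NO3)6 and NaHCO3 in MeCN joins C3 to C3'' (oxidative coupling of a silyl bis-enol ether). Each new centre should form anti to the aryl group on its own ring, which leads to 22.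

Step 10. During elimination or handling the exocyclic double bond may drift into ring F, which aromatises it to the flavone and loses C2''. Ring F may also open through the C3'' enolate.
The fallback keeps the enedione latent. It sets out from 14 and comes back at 18.
- Compound 14 is acetylated (Ac2O, pyridine) to the aldol acetate F5.
- The tert-butyl ester is cleaved with CF3CO2H to the acetate acid F6.
- F6 is placed directly under the conditions of step 12 with 2 equiv of K2HPO4. Loss of acetic acid then forms 18 in the flask, and 18 is consumed as it appears.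

Step 2. Addition to the electron-rich chromone may be slow, protodeboronation of 3 may compete, and the enantioselectivity may be insufficient.
The fallback replaces enantioselective bond formation by kinetic resolution. It sets out from 2 and 3 and comes back at 4.
- Addition with the achiral catalyst Pd(OCOCF3)2/2,2'-bipyridine gives the racemic flavanone F7.
- Asymmetric transfer hydrogenation with RuCl(p-cymene)(TsDPEN) and HCO2H/Et3N follows, using the ligand enantiomer that reduces the 2R ketone faster. It converts the unwanted enantiomer into the cis-flavan-4-ol F8, which is separated by chromatography from unreacted 4.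

Further compounds
F1 | step 12 | (E)-3-(dimethylamino)-1-[2-hydroxy-4,6-bis(benzyloxy)phenyl]prop-2-en-1-one | CN(C)/C=C/C(=O)c1c(O)cc(OCc2ccccc2)cc1OCc1ccccc1
F2 | step 12 | 5,7-bis(benzyloxy)chromone | O=c1ccoc2cc(OCc3ccccc3)cc(OCc3ccccc3)c12
F3 | step 12 | (2S)-5,7-bis(benzyloxy)-2-[4-(benzyloxy)phenyl]chroman-4-one | O=C1C[C@@H](c2ccc(OCc3ccccc3)cc2)Oc2cc(OCc3ccccc3)cc(OCc3ccccc3)c12
F4 | step 12 | mixed diisopropylsilyl bis-enol ether of 4 and F3 | CC(C)[Si](OC1=C[C@@H](c2ccc(OCc3ccccc3)cc2)Oc2cc(OCc3ccccc3)ccc12)(OC1=C[C@@H](c2ccc(OCc3ccccc3)cc2)Oc2cc(OCc3ccccc3)cc(OCc3ccccc3)c12)C(C)C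
F5 | step 10 | acetate of aldol 14 | O=C1c2ccc(OCc3ccccc3)cc2O[C@H](c2ccc(OCc3ccccc3)cc2)[C@H]1C(OC(C)=O)C(=O)c1c(OCc2ccccc2)cc(OCc2ccccc2)cc1OC(C(=O)OC(C)(C)C)c1ccc(OCc2ccccc2)cc1
F6 | step 10 | acetate acid from F5 | O=C1c2ccc(OCc3ccccc3)cc2O[C@H](c2ccc(OCc3ccccc3)cc2)[C@H]1C(OC(C)=O)C(=O)c1c(OCc2ccccc2)cc(OCc2ccccc2)cc1OC(C(=O)O)c1ccc(OCc2ccccc2)cc1
F7 | step 2 | racemic 7-(benzyloxy)-2-[4-(benzyloxy)phenyl]chroman-4-one | O=C1CC(c2ccc(OCc3ccccc3)cc2)Oc2cc(OCc3ccccc3)ccc12
F8 | step 2 | (2R,4R)-7-(benzyloxy)-2-[4-(benzyloxy)phenyl]chroman-4-ol | O[C@@H]1C[C@H](c2ccc(OCc3ccccc3)cc2)Oc2cc(OCc3ccccc3)ccc12
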